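**Plan**
- Retrosynthesis (germacrane numbering): remove the C8 angelate; cut the lactone C6–O bond together with C5–O, which leads back to a ring-cis C5=C6 alkene in the ten-membered carbocycle; then cut C5=C6 (ring-closing metathesis), C7–C8 (allylation of a C8 aldehyde) and C1=C10 (Wittig).
- Forward: a myrcene-derived C1–C5/C15 aldehyde and a succinate-type ylide give the (E)-enoate C8 aldehyde; an acrolein-derived dienyl bromide is added at C7–C8; metathesis closes the ten-membered ring; the γ-lactone closes in the key step; the angelate goes on last.
- Enabling feature: in the ten-membered ring the C8 hydroxyl is homoallylic to the cis C5=C6 alkene, and the C12 carboxyl (on C11 at C7) is γ,δ to it. The threo C5–OH/C6–O pair with the trans-fused five-membered lactone (O, C12, C11, C7, C6) is what anti addition of these two oxygens across that alkene gives.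
- Stereochemistry: C7 and C8 come from the ligand-controlled, syn-selective chromium allylation; C5 and C6 are relayed from them in the key step (hydroxyl-directed face, inversion at C6); C1=C10 comes from the E-selective Wittig, C5=C6 is cis by ring size, and the angelate is Z from angelic acid.

Key step: step 11

Remark: positions are given in germacrane numbering throughout; the C12 acid is carried as its 2-(trimethylsilyl)ethyl ester and freed only inside the key step, because a free 8-hydroxy-12-acid would close to the 8,12-olide and would offer vanadium a second ligand.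

Step 1
Reactants: 1 myrcene
Product: 2 myrcene 6,7-epoxide (racemic)
Conditions: mCPBA (1.0 equiv), CH2Cl2, 0 °C
Reagents that add atoms: mCPBA, O=C(OO)c1cccc(Cl)c1
Why: Prilezhaev epoxidation, in which the electron-rich trisubstituted alkene should react well ahead of the conjugated diene; the new stereocentre is racemic and is destroyed in step 2.

Step 2
Reactants: 2 myrcene 6,7-epoxide
Product: 4 4-methylidenehex-5-enal, via diol 3 (not isolated)
Conditions: H5IO6 (1.1 equiv), THF/Et2O, 0 °C
Reagents that add atoms: none
Why: Acid-mediated hydration of the epoxide (water enters at the tertiary carbon) followed by Malaprade glycol cleavage in the same flask, which leaves the diene untouched and releases the C1 aldehyde.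

Step 3
Reactants: 5 methyl (triphenylphosphoranylidene)acetate (2 equiv); 6 2-bromo-N-methoxy-N-methylacetamide
Product: 8 methyl 4-[methoxy(methyl)amino]-4-oxo-2-(triphenylphosphoranylidene)butanoate, via phosphonium bromide 7 (not isolated)
Conditions: EtOAc, 70 °C; filtration
Reagents that add atoms: none
Why: C-alkylation of a stabilised ylide by an α-bromo amide followed by transylidation, in which the second equivalent of 5 deprotonates salt 7 to the α-substituted stabilised ylide.

Step 4
Reactants: 4 4-methylidenehex-5-enal; 8 substituted ylide
Product: 9 methyl (2E)-2-{2-[methoxy(methyl)amino]-2-oxoethyl}-6-methylideneocta-2,7-dienoate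
Conditions: toluene, 70 °C
Reagents that add atoms: none
Why: Wittig olefination with an α-branched stabilised ylide, which under reversible addition should place the C2 chain trans to the ester (E), the geometry that is ring-cis at C1=C10 in the target.

Step 5
Reactants: 9 N-methoxy-N-methylamide
Product: 11 methyl (2E)-6-methylidene-2-(2-oxoethyl)octa-2,7-dienoate (C8 aldehyde), via aluminium hemiaminal 10 (not isolated)
Conditions: iBu2AlH (1.1 equiv), THF, −78 °C; aq. potassium sodium tartrate, 0 °C
Reagents that add atoms: none
Why: Weinreb amide reduction, in which the chelated adduct 10 holds the aldehyde oxidation level until work-up and the amide should react ahead of the hindered conjugated methyl ester at −78 °C; the β,γ-unsaturated aldehyde is used at once without chromatography.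

Step 6
Reactants: 12 acryloyl chloride; 13 2-(trimethylsilyl)ethanol
Product: 14 2-(trimethylsilyl)ethyl acrylate
Conditions: Et3N (1.1 equiv), CH2Cl2, 0 °C
Reagents that add atoms: none
Why: Acylation of a primary alcohol by an acid chloride, which installs an ester that later comes off with fluoride under non-acidic conditions.

Step 7
Reactants: 14 2-(trimethylsilyl)ethyl acrylate; 15 acrolein
Product: 16 2-(trimethylsilyl)ethyl 3-hydroxy-2-methylidenepent-4-enoate (racemic)
Conditions: DABCO (20 mol%), dioxane/H2O, 0 °C to rt
Reagents that add atoms: none
Why: Morita–Baylis–Hillman reaction with acrolein as the aldehyde partner; the carbinol stereocentre is racemic and is removed by the allylic transposition in step 8.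

Step 8
Reactants: 16 Morita–Baylis–Hillman alcohol
Product: 17 2-(trimethylsilyl)ethyl (2Z)-2-(bromomethyl)penta-2,4-dienoate
Conditions: PBr3 (0.4 equiv), Et2O, −10 to 0 °C
Reagents that add atoms: PBr3, BrP(Br)Br
Why: Allylic bromination with SN2′ transposition, the standard fate of Morita–Baylis–Hillman alcohols, which should give the conjugated dienoate with the vinyl group cis to CH2Br as the thermodynamic isomer.

Step 9
Reactants: 11 C8 aldehyde; 17 dienyl bromide
Product: 20 acyclic (7R,8R)-hydroxy tetraene diester, via allylchromium dichloride 18 (not isolated), via silyl ether 19 (not isolated)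
Conditions: CrCl2 (10 mol%), chiral tridentate carbazole bis(oxazoline) ligand (12 mol%), iPr2NEt (30 mol%), Mn powder (2 equiv), TMSCl (1.5 equiv), THF, 0 °C; then aq. citric acid, 0 °C
Reagents that add atoms: none
Why: Catalytic asymmetric Nozaki–Hiyama–Kishi 2-(alkoxycarbonyl)allylation: the trivalent chromium pentadienyl species adds through its γ-carbon (C7) in a chair transition state with the vinyl group (cis to the metalated CH2) axial, which should give the syn adduct (cis-lactone series), while the ligand enantiomer is chosen to direct attack to the Si face of the aldehyde, so that C8 and C7 are both R; the sense of induction is assigned by analogy and is to be confirmed on the first adduct.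

Step 10
Reactants: 20 acyclic hydroxy tetraene diester
Product: 21 ten-membered (7R,8R)-hydroxy triene ester with ring-cis C5=C6
Conditions: second-generation Grubbs catalyst (10 mol% in two portions), toluene (0.001 M), 60 °C
Reagents that add atoms: none
Why: Diene–ene ring-closing metathesis between the C6 vinyl group and the only monosubstituted alkene of the 2-substituted butadiene (the 1,1-disubstituted and electron-poor alkenes should not compete); the ring-cis C1=C10 alkene already turns the chain, the product is a low-strain cis,cis-cyclodeca-1,6-diene, and a ten-membered ring should close to the cis alkene.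

Step 11
Reactants: 21 ten-membered hydroxy triene ester
Product: 24 (5S,6S,7R,8R)-5,8-dihydroxy 6,12-lactone (8-deacyl target), via epoxy alcohol ester 22 (not isolated), via epoxy acid 23 (not isolated)
Conditions: VO(acac)2 (5 mol%), TBHP (1.3 equiv, decane), CH2Cl2, 0 °C; aq. Na2S2O3 wash, solvent switch; TBAF (1.5 equiv), THF, 0 °C; then AcOH (2 equiv), 0 °C to rt
Reagents that add atoms: tert-butyl hydroperoxide, CC(C)(C)OO
Why: VO(acac)2 is oxidised by TBHP to a pentavalent vanadium alkylperoxide that binds the C8 hydroxyl as a vanadate ester and passes oxygen intramolecularly to the homoallylic C5=C6 alkene, giving cis-oxirane 22; fluoride then removes the 2-(trimethylsilyl)ethyl group by β-elimination and the C12 carboxylate, buffered by AcOH, attacks C6 from the rear (SN2), so that the γ-lactone closes and C5 keeps the oxirane oxygen as the free hydroxyl. The closest known reaction types are the hydroxyl-directed vanadium epoxidation of homoallylic alcohols and the lactonisation of γ,δ-epoxy acids to δ-hydroxy-γ-lactones. The lactone ring (O, C12, C11, C7, C6) closes 5-exo-tet, and because C11 and the oxirane oxygen lie on opposite faces the fusion is trans. C5 (S) is set by the face of oxygen transfer: A(1,3) strain with the cis C4 substituent keeps H7 in the alkene plane, so C8 with its vanadate sits over one face and C11 over the other; C6 (S) is set by inversion of the (6R) oxirane carbon, which makes the C5–OH/C6–O pair threo. The step needs site selectivity (C5=C6 over the enoate, the acrylate and C4=C15), face selectivity and attack at C6 instead of allylic C5 or SN2′ at C15: the first two come from the C8 hydroxyl, which is the only ligand for vanadium while C12 is still an ester and reaches only one electron-rich alkene, and the third comes from the five-membered tether and from opening with a carboxylate under non-ionising, weakly acidic conditions.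

Step 12
Reactants: 24 diol lactone; 25 angelic acid
Product: 27 target CNP0163095.1, via mixed anhydride 26 (not isolated)
Conditions: 25 (1.5 equiv), 2,4,6-trichlorobenzoyl chloride (1.5 equiv), Et3N (3 equiv), toluene, rt; then 24, toluene, 80 °C
Reagents that add atoms: none
Why: Yamaguchi-type esterification through the mixed anhydride without DMAP, a known way to form angelates without Z to E isomerisation; the bulky anhydride should acylate the C8 hydroxyl (CH2 neighbour) in preference to the allylic C5 hydroxyl, which lies between the sp2 carbon C4 and the lactone carbinol C6, and no stereocentre is touched.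

**Compound list**
1 | myrcene (7-methyl-3-methylideneocta-1,6-diene) | C=CC(=C)CCC=C(C)C | starting material
2 | myrcene 6,7-epoxide; 2,2-dimethyl-3-(3-methylidenepent-4-en-1-yl)oxirane, racemic | C=CC(=C)CCC1OC1(C)C | intermediate
3 | 2-methyl-6-methylideneoct-7-ene-2,3-diol (not isolated) | C=CC(=C)CCC(O)C(C)(C)O | intermediate
4 | 4-methylidenehex-5-enal | C=CC(=C)CCC=O | intermediate
5 | methyl (triphenylphosphoranylidene)acetate | COC(=O)C=P(c1ccccc1)(c1ccccc1)c1ccccc1 | starting material
6 | 2-bromo-N-methoxy-N-methylacetamide | CON(C)C(=O)CBr | starting material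
7 | {1-methoxy-4-[methoxy(methyl)amino]-1,4-dioxobutan-2-yl}triphenylphosphonium bromide (not isolated) | COC(=O)C(CC(=O)N(C)OC)[P+](c1ccccc1)(c1ccccc1)c1ccccc1.[Br-] | intermediate
8 | methyl 4-[methoxy(methyl)amino]-4-oxo-2-(triphenylphosphoranylidene)butanoate | COC(=O)C(CC(=O)N(C)OC)=P(c1ccccc1)(c1ccccc1)c1ccccc1 | intermediate
9 | methyl (2E)-2-{2-[methoxy(methyl)amino]-2-oxoethyl}-6-methylideneocta-2,7-dienoate | C=CC(=C)CC/C=C(\CC(=O)N(C)OC)C(=O)OC | intermediate
10 | O-(diisobutylaluminio) hemiaminal of 9 (not isolated) | C=CC(=C)CC/C=C(\CC(O[Al](CC(C)C)CC(C)C)N(C)OC)C(=O)OC | intermediate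
11 | methyl (2E)-6-methylidene-2-(2-oxoethyl)octa-2,7-dienoate (C8 aldehyde) | C=CC(=C)CC/C=C(\CC=O)C(=O)OC | intermediate
12 | acryloyl chloride | C=CC(=O)Cl | starting material
13 | 2-(trimethylsilyl)ethanol | C[Si](C)(C)CCO | starting material
14 | 2-(trimethylsilyl)ethyl acrylate | C=CC(=O)OCC[Si](C)(C)C | intermediate
15 | acrolein | C=CC=O | starting material
16 | 2-(trimethylsilyl)ethyl 3-hydroxy-2-methylidenepent-4-enoate, racemic | C=CC(O)C(=C)C(=O)OCC[Si](C)(C)C | intermediate
17 | 2-(trimethylsilyl)ethyl (2Z)-2-(bromomethyl)penta-2,4-dienoate (vinyl cis to CH2Br) | C=C/C=C(\CBr)C(=O)OCC[Si](C)(C)C | intermediate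
18 | allylchromium dichloride from 17 (trivalent chromium, chiral ligand omitted; not isolated) | C=C/C=C(\C[Cr](Cl)Cl)C(=O)OCC[Si](C)(C)C | intermediate
19 | C8 O-trimethylsilyl ether of 20 (not isolated) | C=C(C(=O)OCC[Si](C)(C)C)[C@@H](C=C)[C@H](O[Si](C)(C)C)C/C(C(=O)OC)=C\CCC(=C)C=C | intermediate
20 | methyl (2E)-2-[(2R,3R)-3-ethenyl-2-hydroxy-4-{[2-(trimethylsilyl)ethoxy]carbonyl}pent-4-en-1-yl]-6-methylideneocta-2,7-dienoate | C=C(C(=O)OCC[Si](C)(C)C)[C@@H](C=C)[C@H](O)C/C(C(=O)OC)=C\CCC(=C)C=C | intermediate
21 | ten-membered ring (cyclodeca-1,6-diene; 1(10)E, 5Z): CO2Me on C10, exocyclic C4=C15, (8R)-OH, (7R)-C(=CH2)CO2CH2CH2SiMe3 | C=C(C(=O)OCC[Si](C)(C)C)[C@@H]1[C@H](O)C/C(C(=O)OC)=C\CCC(=C)/C=C\1 | intermediate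
22 | (5S,6R)-5,6-epoxide of 21, oxirane cis to the C8 hydroxyl (not isolated) | C=C(C(=O)OCC[Si](C)(C)C)[C@@H]1[C@H](O)C/C(C(=O)OC)=C\CCC(=C)[C@@H]2O[C@H]12 | intermediate
23 | (5S,6R)-5,6-epoxy 8-hydroxy 12-acid, formed as its tetrabutylammonium carboxylate (not isolated) | C=C(C(=O)O)[C@@H]1[C@H](O)C/C(C(=O)OC)=C\CCC(=C)[C@@H]2O[C@H]12 | intermediate
24 | 8-deacyl target: (5S,6S,7R,8R)-5,8-dihydroxy trans-fused 6,12-lactone with C14 methyl ester | C=C1C(=O)O[C@H]2[C@H]1[C@H](O)C/C(C(=O)OC)=C\CCC(=C)[C@@H]2O | intermediate
25 | angelic acid, (2Z)-2-methylbut-2-enoic acid | C/C=C(/C)C(=O)O | starting material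
26 | angelic 2,4,6-trichlorobenzoic anhydride (not isolated) | C/C=C(/C)C(=O)OC(=O)c1c(Cl)cc(Cl)cc1Cl | intermediate
27 | CNP0163095.1, the 8-O-angelate of 24 | C=C1C(=O)O[C@H]2[C@H]1[C@H](OC(=O)/C(C)=C\C)C/C(C(=O)OC)=C\CCC(=C)[C@@H]2O | target

**Step count and risks**

Total steps: 12. Longest linear sequence: 8 (steps 1, 2, 4, 5, 9, 10, 11, 12).

Most likely to fail, in this order:

1. Step 10. The open chain may oligomerise by intermolecular metathesis faster than it closes, or the catalyst may rest as a conjugated vinylcarbene on the diene terminus. The fallback sets out from 20 and holds the two reacting arms cis on a five-membered ring before metathesis. Acid-catalysed lactonisation of 20 (CSA, CH2Cl2, rt) should give the cis-β-vinyl α-methylene-γ-butyrolactone F1 (the 8,12-olide). Ring-closing metathesis of this preorganised triene under the conditions of step 10 should give the cis-fused bicyclic lactone F2. The lactone is opened with LiOH (1 equiv, THF/H2O, 0 °C), the carboxylate is brought to pH 5 in the cold, and the hydroxy acid F3 is taken at once into VO(acac)2/TBHP. The epoxy acid so formed is 23, which closes to 24, so the route is rejoined at 23.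

2. Step 11. Oxygen transfer may show poor facial selectivity, or the Lewis-acidic vanadium may ionise the vinyl oxirane at allylic C5 before the carboxylate is set free. The fallback sets out from 21 and replaces substrate direction by reagent control without a metal: Shi epoxidation with the oxazolidinone-fused sugar-derived ketone made for conjugated cis-alkenes (KHSO5, K2CO3 buffer, MeCN/dimethoxymethane, 0 °C), using the catalyst enantiomer whose spiro transition state leads to the (5S,6R) oxirane. The enoate and the acrylate are inert to the electrophilic dioxirane. This gives 22, where the route is rejoined and continued with the fluoride and acetic acid stage; no new compound arises.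

3. Step 9. Enantioselectivity may erode, or aldehyde 11 may isomerise into conjugation under the amine and chlorosilane of the catalytic cycle. The fallback sets out from 16 and changes the allyl donor to boron under Brønsted acid control. Acetylation (Ac2O, pyridine, DMAP) gives the allylic acetate F4. Copper-catalysed SN2′ borylation (B2pin2, CuCl, KOAc, DMF) should give the pinacol allylboronate F5 with the vinyl group cis to the CH2B arm. Allylboration of 11 with F5 under a chiral BINOL-derived phosphoric acid (TRIP, 5 mol%, toluene, −30 °C) passes through a closed chair transition state, so the same syn adduct is expected, with the acid enantiomer chosen for Si-face attack. After aqueous work-up this gives 20, where the route is rejoined.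

Further compounds
F1 | step 10 | (4R,5R)-cis-4-ethenyl-3-methylidene-5-substituted γ-butyrolactone (acyclic 8,12-olide from 20) | C=C1C(=O)O[C@H](C/C(C(=O)OC)=C\CCC(=C)C=C)[C@@H]1C=C
F2 | step 10 | ten-membered ring cis-fused 8,12-olide with ring-cis C5=C6 | C=C1C(=O)O[C@@H]2C/C(C(=O)OC)=C\CCC(=C)/C=C\[C@H]12
F3 | step 10 | ten-membered (7R,8R)-8-hydroxy triene 12-acid | C=C(C(=O)O)[C@@H]1[C@H](O)C/C(C(=O)OC)=C\CCC(=C)/C=C\1
F0 | step 11 | none | none
F4 | step 9 | 2-(trimethylsilyl)ethyl 3-acetoxy-2-methylidenepent-4-enoate | C=CC(OC(C)=O)C(=C)C(=O)OCC[Si](C)(C)C
F5 | step 9 | 2-(trimethylsilyl)ethyl (2E)-2-[(4,4,5,5-tetramethyl-1,3,2-dioxaborolan-2-yl)methyl]penta-2,4-dienoate (vinyl cis to CH2B) | C=C/C=C(\CB1OC(C)(C)C(C)(C)O1)C(=O)OCC[Si](C)(C)C
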